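The readings were generated by integration with constants of no real substance; scatter was added.

N = 6.67 is the number to reckon with: the time allowed in the flask divided by a stopping time τ, counted in stopping times. Here τ is the time by which the beta run had stopped, stretched by the ratio of the Z charges on the assumption that the pace goes with Z.

- beta: Z 2 M; E 0.50 M; run made earlier
- flask: Z 1.0 M; E 0.500 M; time 40 min

beta run (percent of the Z and E together charged)

| time / min | J / % | D / % |
|---|---|---|
| 0.333 | 1.2 | 6.5 |
| 1.00 | 4.1 | 13.4 |
| 2.00 | 8.2 | 16.8 |
| 3.00 | 10.5 | 18.8 |
| 4.00 | 10.8 | 18.6 |

(readings scatter by 0.5 percentage points)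

- ratio of J to D at 2.5 s
- ratio of J to D at 80 s
- ratio of J to D at 40 min



Between 3.00 min and 4.00 min of the beta run J rose by 0.3 percentage points and D fell by 0.2 points, against a scatter of 0.5 points, so that run counts as stopped, and τ is 6.00 min for the flask. Because N stands well above one, the reckoning here takes the latest question as an end ratio and starts from the ratio of J to D in the last beta readings, 0.581. With the same stretching, 80 s in the flask matches 0.667 min of the beta run, between two readings whose ratios average 0.245. But 2.5 s matches 1.25 s, far before the first reading at 0.333 min, so one number serves the end and gives no ratio for the start.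

The forecast, reasoning that “J lags D”, gives 0.018, 0.33 and 0.7, and its values at 80 s and 40 min are higher than those of this reckoning.

The flask gives 1.01 at 2.5 s, 0.500 at 80 s and 0.725 at 40 min, so the forecast lies below by a factor of 56.1 at the earliest time, where N gave no ratio.

    E ⇌ X (K = 1.50, k = 0.130 /s)
    E → J (k = 0.0130 /s)
    Z + D → L (k = 0.00670 /M/s)
    Z → D (k = 0.00480 /s)
    Z ⇌ E (K = 0.330, k = 0.00590 /s)
    2 E → Q (k = 0.150 /M/s)

In the flask half of the turnover from Z to D is done by 1.29 min, far earlier than the 40 min allowed, and 98 % of it by 8.00 min, later than the τ of 6.00 min. The neighbour flask with 0.40 M of Z has N = 2.67, and at 40.0 min it stands at Z 0 %, E 0 % and a ratio of J to D of 0.887.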